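**Retrosynthetic overview**

- Feature: ring A (benzoate ring with the ester carboxyl on C1, OH on C2 and C4, the 8-hydroxyundecyl chain on C6) and ring B (3,5-dihydroxyphenyl ring with the chain on C1) have the same oxygen/alkyl pattern. Ring B is ring A without its carboxyl carbon, so each ring can grow from an alk-2-ynoate whose two alkyne carbons become the carboxyl-bearing and the chain-bearing ring carbons.
- Target 22 ⇐ thermal decarboxylation of ring B acid 21 ⇐ acid deprotection of bis-resorcylate 20 ⇐ twofold Diels–Alder/retro-Diels–Alder of diyne diester 14 with two molecules of bis(silyloxy)diene 18 (from dimedone). Rings A and B form in the same operation, with no set order between them.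
- 14 ⇐ invertive Mitsunobu esterification of ynoic acid 11 with hydroxy ynoate 13; 13 is made from 11 by tert-butyl esterification and desilylation, so one (S)-acid supplies both halves.
- 11 ⇐ carboxylation of (S)-alkyne 9 ⇐ Ohira–Bestmann homologation of aldehyde 8 ⇐ hydroboration/oxidation of alkene 5 ⇐ CuI-catalysed opening of (S)-2-propyloxirane by the Grignard reagent of 7-bromohept-1-ene.

Key step: step 12

Remark: (S)-2-propyloxirane, 7-bromohept-1-ene and dimedone are taken as purchased. Acid 11 is divided: one portion goes through steps 7 and 8 to alcohol 13, the other is the acyl partner in step 9. The aryl trimethylsilyl ethers of 20 are hydrolytically labile, so 20 is carried crude into step 13; partly desilylated material converges on 21 there.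

**Route**

Step 1
Reactants: 1 7-bromohept-1-ene; 2 (S)-2-propyloxirane
Product: 4 (S)-dodec-11-en-4-ol, via hept-6-en-1-ylmagnesium bromide 3 (not isolated)
Conditions: Mg, THF, rt to 40 °C; then CuI (10 mol%), 2, THF, −30 to 0 °C; aq NH4Cl
Reagents that add atoms: none
Why: Copper-catalysed Grignard opening of a terminal epoxide is an SN2 attack at the unsubstituted CH2 carbon, so the C–O bond of the stereocenter is untouched and the (S) configuration of 2 becomes C4 of 4.

Step 2
Reactants: 4 (S)-dodec-11-en-4-ol
Product: 5 (S)-tert-butyl(dodec-11-en-4-yloxy)dimethylsilane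
Conditions: TBSCl, imidazole, DMF, rt
Reagents that add atoms: tert-butyldimethylsilyl chloride, CC(C)(C)[Si](C)(C)Cl
Why: Standard silylation of a secondary alcohol (TBS protection) masks the carbinol for the organoborane and organolithium chemistry that follows.

Step 3
Reactants: 5 (S)-tert-butyl(dodec-11-en-4-yloxy)dimethylsilane
Product: 7 (S)-9-((tert-butyldimethylsilyl)oxy)dodecan-1-ol, via B-alkyl-9-borabicyclo[3.3.1]nonane 6 (not isolated)
Conditions: 9-BBN, THF, 0 °C to rt; then 3 M NaOH, 30% H2O2, 0 °C to rt
Reagents that add atoms: hydrogen peroxide, OO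
Why: Brown hydroboration–oxidation with 9-BBN is anti-Markovnikov on the terminal alkene and gives the primary alcohol, and the silyl ether is inert to both stages.

Step 4
Reactants: 7 (S)-9-((tert-butyldimethylsilyl)oxy)dodecan-1-ol
Product: 8 (S)-9-((tert-butyldimethylsilyl)oxy)dodecanal
Conditions: TEMPO (10 mol%), PhI(OAc)2, CH2Cl2, rt
Reagents that add atoms: none
Why: TEMPO-catalysed oxidation with PhI(OAc)2 as terminal oxidant stops at the aldehyde and tolerates the silyl ether.

Step 5
Reactants: 8 (S)-9-((tert-butyldimethylsilyl)oxy)dodecanal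
Product: 9 (S)-tert-butyldimethyl(tridec-12-yn-4-yloxy)silane
Conditions: dimethyl (1-diazo-2-oxopropyl)phosphonate, K2CO3, MeOH, 0 °C to rt
Reagents that add atoms: dimethyl (1-diazo-2-oxopropyl)phosphonate, CC(=O)C(=[N+]=[N-])P(=O)(OC)OC
Why: Seyferth–Gilbert homologation with the Ohira–Bestmann reagent turns the unbranched aldehyde into the terminal alkyne with one added carbon under mild carbonate conditions that leave the silyl ether alone.

Step 6
Reactants: 9 (S)-tert-butyldimethyl(tridec-12-yn-4-yloxy)silane
Product: 11 (S)-11-((tert-butyldimethylsilyl)oxy)tetradec-2-ynoic acid, via lithium acetylide 10 (not isolated)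
Conditions: n-BuLi, THF, −78 °C; CO2 (dry gas), −78 °C to rt; cold 0.5 M HCl to pH 3
Reagents that add atoms: carbon dioxide, O=C=O
Why: Carboxylation of a lithium acetylide with CO2 is the standard route to alk-2-ynoic acids, and brief cold acidification leaves the secondary TBS ether in place.

Step 7
Reactants: 11 (S)-11-((tert-butyldimethylsilyl)oxy)tetradec-2-ynoic acid
Product: 12 tert-butyl (S)-11-((tert-butyldimethylsilyl)oxy)tetradec-2-ynoate
Conditions: tert-butyl 2,2,2-trichloroacetimidate (2.5 equiv), cyclohexane–CH2Cl2 (2:1), rt; filtration of trichloroacetamide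
Reagents that add atoms: tert-butyl 2,2,2-trichloroacetimidate, CC(C)(C)OC(=N)C(Cl)(Cl)Cl
Why: In this acid–imidate esterification the acidic alk-2-ynoic acid protonates the imidate and its carboxylate captures the tert-butyl group, so no base or nucleophilic catalyst that could add to the ynoate is present, and without an added Lewis acid the secondary TBS ether and the (S) center are untouched.

Step 8
Reactants: 12 tert-butyl (S)-11-((tert-butyldimethylsilyl)oxy)tetradec-2-ynoate
Product: 13 tert-butyl (S)-11-hydroxytetradec-2-ynoate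
Conditions: HF·pyridine, pyridine, THF, 0 °C to rt
Reagents that add atoms: none
Why: Buffered fluoride desilylation frees the secondary alcohol without conjugate addition to the ynoate or loss of the tert-butyl ester, and the (S) center is not involved.

Step 9
Reactants: 11 (S)-11-((tert-butyldimethylsilyl)oxy)tetradec-2-ynoic acid; 13 tert-butyl (S)-11-hydroxytetradec-2-ynoate
Product: 14 tert-butyl (R)-11-{[(S)-11-((tert-butyldimethylsilyl)oxy)tetradec-2-ynoyl]oxy}tetradec-2-ynoate
Conditions: PPh3, DIAD, THF, 0 °C (betaine formed first); then 11 and 13, 0 °C to rt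
Reagents that add atoms: none
Why: In this Mitsunobu esterification the acidic alk-2-ynoic acid (pKa about 2.6) displaces the oxyphosphonium of the unhindered secondary alcohol by SN2, inverting the (S) carbinol of 13 to the (R) ester center of 14 while the (S) center of 11 is a spectator.

Step 10
Reactants: 15 dimedone (5,5-dimethylcyclohexane-1,3-dione)
Product: 16 5,5-dimethyl-3-((trimethylsilyl)oxy)cyclohex-2-en-1-one
Conditions: TMSCl, Et3N, THF, 0 °C to rt; filtration, distillation
Reagents that add atoms: chlorotrimethylsilane, C[Si](C)(C)Cl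
Why: O-silylation of the enol form of the cyclic 1,3-diketone (silyl enol ether formation) gives the vinylogous silyl ester and leaves the alpha-prime CH2 as the kinetic site for deprotonation.

Step 11
Reactants: 16 5,5-dimethyl-3-((trimethylsilyl)oxy)cyclohex-2-en-1-one
Product: 18 5,5-dimethyl-1,3-bis((trimethylsilyl)oxy)cyclohexa-1,3-diene, via lithium dienolate 17 (not isolated)
Conditions: LDA, THF, −78 °C; TMSCl, −78 °C to rt; pentane, filtration, distillation (no aqueous work-up)
Reagents that add atoms: chlorotrimethylsilane, C[Si](C)(C)Cl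
Why: Kinetic alpha-prime deprotonation of the 3-silyloxy enone with LDA and O-silylation of the cross-conjugated dienolate (kinetic silyl enol ether formation) gives the 1,3-bis(silyloxy)diene.

Step 12
Reactants: 14 tert-butyl (R)-11-{[(S)-11-((tert-butyldimethylsilyl)oxy)tetradec-2-ynoyl]oxy}tetradec-2-ynoate; 18 5,5-dimethyl-1,3-bis((trimethylsilyl)oxy)cyclohexa-1,3-diene (two equivalents react)
Product: 20 tert-butyl 2-[(R)-8-({2-[(S)-8-((tert-butyldimethylsilyl)oxy)undecyl]-4,6-bis((trimethylsilyl)oxy)benzoyl}oxy)undecyl]-4,6-bis((trimethylsilyl)oxy)benzoate, via bis-bicyclo[2.2.2]octadiene adduct 19 (not isolated)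
Conditions: 18 (6 equiv), neat, sealed tube, Ar, 150–170 °C, 24–48 h; excess 18 distilled off in vacuo; crude 20 used directly
Reagents that add atoms: none
Why: Each ynoate undergoes a thermal normal-electron-demand Diels–Alder reaction with the electron-rich diene 18 to give a bicyclo[2.2.2]octa-2,5-diene (19), which aromatises by retro-Diels–Alder loss of 2-methylpropene from its CH2–CMe2 bridge. The closest known reaction type is the Alder–Rickert synthesis of resorcylates from alk-2-ynoates and 1,3-bis(silyloxy)cyclohexa-1,3-dienes, used here at both ends of one substrate. Ring A and ring B are each closed by an intermolecular (4+2) annulation that forms the bond from the carboxyl-bearing alkyne carbon to the silyloxy-bearing diene terminus and the bond from the chain-bearing alkyne carbon to the CH terminus. No stereocenter is created in the product, since the bridgehead centers of 19 vanish on aromatisation and the two carbinol centers are remote and untouched. The step needs the same regiochemistry in both cycloadditions, and this is secured by the match between the electrophilic beta carbon of each ynoate and the CH terminus of the diene, which carries the largest HOMO coefficient because both silyloxy groups donate to it. Because the 1,5-hydrogen shift of 18 is degenerate and the silyl ethers and the tert-butyl ester only have to last until the acid treatment of step 13, excess diene and long heating can be used to drive the second cycloaddition to completion.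

Step 13
Reactants: 20 tert-butyl 2-[(R)-8-({2-[(S)-8-((tert-butyldimethylsilyl)oxy)undecyl]-4,6-bis((trimethylsilyl)oxy)benzoyl}oxy)undecyl]-4,6-bis((trimethylsilyl)oxy)benzoate
Product: 21 2-[(R)-8-({2,4-dihydroxy-6-[(S)-8-hydroxyundecyl]benzoyl}oxy)undecyl]-4,6-dihydroxybenzoic acid
Conditions: TFA–CH2Cl2 (1:1), iPr3SiH (10 equiv), H2O (5 equiv), 0 °C to rt; evaporate; NaHCO3, MeOH–H2O, 0 °C (cleaves any trifluoroacetate); cold dilute HCl to pH 3
Reagents that add atoms: none
Why: Acidolysis by TFA cleaves the four aryl trimethylsilyl ethers, the secondary TBS ether and the tert-butyl ester (alkyl–oxygen cleavage through the tert-butyl cation, which iPr3SiH reduces to 2-methylpropane before it can alkylate the electron-rich rings), while the ring A ester of a secondary alcohol is stable to these conditions.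

Step 14
Reactants: 21 2-[(R)-8-({2,4-dihydroxy-6-[(S)-8-hydroxyundecyl]benzoyl}oxy)undecyl]-4,6-dihydroxybenzoic acid
Product: 22 (R)-1-(3,5-dihydroxyphenyl)undecan-8-yl 2,4-dihydroxy-6-[(S)-8-hydroxyundecyl]benzoate (CNP0263107.2)
Conditions: degassed dioxane–H2O (9:1), 100 °C, Ar, until CO2 evolution ceases
Reagents that add atoms: none
Why: Thermal protodecarboxylation of a 2,4-dihydroxybenzoic acid proceeds by ipso-protonation of the carboxyl-bearing carbon, which is ortho and para to the two hydroxyl groups, so only the free acid on ring B loses CO2 and the ring A carboxyl, being an ester, stays.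

**Compound list**

1 | 7-bromohept-1-ene | C=CCCCCCBr | starting material
2 | (S)-2-propyloxirane | CCC[C@H]1CO1 | starting material
3 | hept-6-en-1-ylmagnesium bromide | C=CCCCCC[Mg]Br | intermediate
4 | (S)-dodec-11-en-4-ol | CCC[C@H](O)CCCCCCC=C | intermediate
5 | (S)-tert-butyl(dodec-11-en-4-yloxy)dimethylsilane | CCC[C@H](O[Si](C)(C)C(C)(C)C)CCCCCCC=C | intermediate
6 | 9-[(S)-9-((tert-butyldimethylsilyl)oxy)dodecyl]-9-borabicyclo[3.3.1]nonane | CCC[C@H](O[Si](C)(C)C(C)(C)C)CCCCCCCCB1C2CCCC1CCC2 | intermediate
7 | (S)-9-((tert-butyldimethylsilyl)oxy)dodecan-1-ol | CCC[C@H](O[Si](C)(C)C(C)(C)C)CCCCCCCCO | intermediate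
8 | (S)-9-((tert-butyldimethylsilyl)oxy)dodecanal | CCC[C@H](O[Si](C)(C)C(C)(C)C)CCCCCCCC=O | intermediate
9 | (S)-tert-butyldimethyl(tridec-12-yn-4-yloxy)silane | CCC[C@H](O[Si](C)(C)C(C)(C)C)CCCCCCCC#C | intermediate
10 | lithium acetylide of 9 | CCC[C@H](O[Si](C)(C)C(C)(C)C)CCCCCCCC#C[Li] | intermediate
11 | (S)-11-((tert-butyldimethylsilyl)oxy)tetradec-2-ynoic acid | CCC[C@H](O[Si](C)(C)C(C)(C)C)CCCCCCCC#CC(=O)O | intermediate
12 | tert-butyl (S)-11-((tert-butyldimethylsilyl)oxy)tetradec-2-ynoate | CCC[C@H](O[Si](C)(C)C(C)(C)C)CCCCCCCC#CC(=O)OC(C)(C)C | intermediate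
13 | tert-butyl (S)-11-hydroxytetradec-2-ynoate | CCC[C@H](O)CCCCCCCC#CC(=O)OC(C)(C)C | intermediate
14 | tert-butyl (R)-11-{[(S)-11-((tert-butyldimethylsilyl)oxy)tetradec-2-ynoyl]oxy}tetradec-2-ynoate | CCC[C@H](O[Si](C)(C)C(C)(C)C)CCCCCCCC#CC(=O)O[C@H](CCC)CCCCCCCC#CC(=O)OC(C)(C)C | intermediate
15 | dimedone (5,5-dimethylcyclohexane-1,3-dione) | CC1(C)CC(=O)CC(=O)C1 | starting material
16 | 5,5-dimethyl-3-((trimethylsilyl)oxy)cyclohex-2-en-1-one | CC1(C)CC(=O)C=C(O[Si](C)(C)C)C1 | intermediate
17 | lithium 3,3-dimethyl-5-((trimethylsilyl)oxy)cyclohexa-1,5-dien-1-olate | [Li+].CC1(C)C=C([O-])C=C(O[Si](C)(C)C)C1 | intermediate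
18 | 5,5-dimethyl-1,3-bis((trimethylsilyl)oxy)cyclohexa-1,3-diene | CC1(C)CC(O[Si](C)(C)C)=CC(O[Si](C)(C)C)=C1 | intermediate
19 | twofold cycloadduct of 14 and 18: each former ynoate is a 3-alkyl-8,8-dimethyl-1,5-bis((trimethylsilyl)oxy)bicyclo[2.2.2]octa-2,5-diene-2-carboxylate (bridgehead configurations unassigned, mixture) | CCC[C@H](O[Si](C)(C)C(C)(C)C)CCCCCCCC1=C(C(=O)O[C@H](CCC)CCCCCCCC2=C(C(=O)OC(C)(C)C)C3(O[Si](C)(C)C)C=C(O[Si](C)(C)C)C2C(C)(C)C3)C2(O[Si](C)(C)C)C=C(O[Si](C)(C)C)C1C(C)(C)C2 | intermediate
20 | tert-butyl 2-[(R)-8-({2-[(S)-8-((tert-butyldimethylsilyl)oxy)undecyl]-4,6-bis((trimethylsilyl)oxy)benzoyl}oxy)undecyl]-4,6-bis((trimethylsilyl)oxy)benzoate | CCC[C@H](O[Si](C)(C)C(C)(C)C)CCCCCCCc1cc(O[Si](C)(C)C)cc(O[Si](C)(C)C)c1C(=O)O[C@H](CCC)CCCCCCCc1cc(O[Si](C)(C)C)cc(O[Si](C)(C)C)c1C(=O)OC(C)(C)C | intermediate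
21 | 2-[(R)-8-({2,4-dihydroxy-6-[(S)-8-hydroxyundecyl]benzoyl}oxy)undecyl]-4,6-dihydroxybenzoic acid | CCC[C@H](O)CCCCCCCc1cc(O)cc(O)c1C(=O)O[C@H](CCC)CCCCCCCc1cc(O)cc(O)c1C(=O)O | intermediate
22 | (R)-1-(3,5-dihydroxyphenyl)undecan-8-yl 2,4-dihydroxy-6-[(S)-8-hydroxyundecyl]benzoate | CCC[C@H](O)CCCCCCCc1cc(O)cc(O)c1C(=O)O[C@H](CCC)CCCCCCCc1cc(O)cc(O)c1 | target

**Step count**

Total: 14 steps. Longest linear sequence: 12 steps (1, 2, 3, 4, 5, 6, 7, 8, 9, 12, 13, 14).

**Steps most likely to fail**

1. Step 12 (key step). The cycloaddition may be slow because the chain-bearing alkyne carbon has to bond to the diene terminus next to the quaternary carbon. The second annulation may then stall, or the diester may decompose on long heating. Fallback, setting out from 14: an acyclic, more reactive diene is used that aromatises by elimination and not by cycloreversion. Methyl acetoacetate is silylated (TMSCl, Et3N) to methyl 3-((trimethylsilyl)oxy)but-2-enoate F1, and LDA/TMSCl converts this into 1-methoxy-1,3-bis((trimethylsilyl)oxy)buta-1,3-diene F2. Heating 14 with excess F2 (toluene, 100–110 °C) should give the twofold cyclohexa-1,4-diene mixed-ketal adduct F3, with the CH2 terminus of the diene again bonding to the beta carbon of each ynoate. Loss of methanol from each C(OMe)(OSiMe3) carbon aromatises both rings and the sequence comes back to the route at 20; partly desilylated material is taken through step 13 in the same way.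

2. Step 9. The ynoate groups may be consumed by conjugate addition of PPh3 or of the hydrazide anion, or the displacement may be incomplete. Fallback, setting out from 13: the alcohol is converted (MsCl, Et3N, CH2Cl2, 0 °C) into tert-butyl (S)-11-((methylsulfonyl)oxy)tetradec-2-ynoate F4, and acid 11 is converted (Cs2CO3, 0.5 equiv, MeOH, evaporation) into cesium (S)-11-((tert-butyldimethylsilyl)oxy)tetradec-2-ynoate F5. SN2 displacement of F4 by F5 (DMF, 18-crown-6, 40–50 °C) should proceed with inversion and comes back to the route at 14.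

3. Step 13. The tert-butyl cation may escape the scavenger and alkylate the electron-rich rings, or the liberated secondary alcohol may be trifluoroacetylated and not fully released. Fallback, setting out from 20: the tert-butyl ester is cleaved while the phenols are still silylated, with TMSOTf and 2,6-lutidine in CH2Cl2 (0 °C to rt). 2-Methylpropene leaves under buffered, non-protic conditions and the product is trimethylsilyl 2-[(R)-8-({2-[(S)-8-((tert-butyldimethylsilyl)oxy)undecyl]-4,6-bis((trimethylsilyl)oxy)benzoyl}oxy)undecyl]-4,6-bis((trimethylsilyl)oxy)benzoate F6. HF·pyridine in THF–pyridine then removes all six silyl groups and the sequence comes back to the route at 21.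

**Further compounds**

F1 | step 12 | methyl 3-((trimethylsilyl)oxy)but-2-enoate | COC(=O)C=C(C)O[Si](C)(C)C
F2 | step 12 | 1-methoxy-1,3-bis((trimethylsilyl)oxy)buta-1,3-diene | COC(O[Si](C)(C)C)=CC(=C)O[Si](C)(C)C
F3 | step 12 | twofold cycloadduct of 14 and F2: each former ynoate is a 2-alkyl-6-methoxy-4,6-bis((trimethylsilyl)oxy)cyclohexa-1,4-diene-1-carboxylate (ketal configurations unassigned) | CCC[C@H](O[Si](C)(C)C(C)(C)C)CCCCCCCC1=C(C(=O)O[C@H](CCC)CCCCCCCC2=C(C(=O)OC(C)(C)C)C(OC)(O[Si](C)(C)C)C=C(O[Si](C)(C)C)C2)C(OC)(O[Si](C)(C)C)C=C(O[Si](C)(C)C)C1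
F4 | step 9 | tert-butyl (S)-11-((methylsulfonyl)oxy)tetradec-2-ynoate | CCC[C@H](OS(C)(=O)=O)CCCCCCCC#CC(=O)OC(C)(C)C
F5 | step 9 | cesium (S)-11-((tert-butyldimethylsilyl)oxy)tetradec-2-ynoate | [Cs+].CCC[C@H](O[Si](C)(C)C(C)(C)C)CCCCCCCC#CC(=O)[O-]
F6 | step 13 | trimethylsilyl 2-[(R)-8-({2-[(S)-8-((tert-butyldimethylsilyl)oxy)undecyl]-4,6-bis((trimethylsilyl)oxy)benzoyl}oxy)undecyl]-4,6-bis((trimethylsilyl)oxy)benzoate | CCC[C@H](O[Si](C)(C)C(C)(C)C)CCCCCCCc1cc(O[Si](C)(C)C)cc(O[Si](C)(C)C)c1C(=O)O[C@H](CCC)CCCCCCCc1cc(O[Si](C)(C)C)cc(O[Si](C)(C)C)c1C(=O)O[Si](C)(C)C
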